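**Strategy.** Everything rests on the C5–C5a bond of the 2,5-dihydro-1-benzoxepine (O1, C2, C3(Me)=C4, C5, C5a–C9a): the bond from the allylic CH2 to the ring-A carbon lying between C9a–O1 and C6–OH. A zerovalent-palladium Tsuji–Trost C-allylation closes the oxepine in one operation, without protecting groups. Its precursor is the 4'-O-(4-acetoxy-2-methylbut-2-enyl) ether of 3-hydroxyphloretin. The step exploits three features: ring A of this ether is twofold-symmetric, so both CH carbons ortho to the ether oxygen are equivalent; these carbons have phloroglucinol-type nucleophilicity; and C3–C4–C5 is an allyl unit whose unsubstituted end is C5.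

Key step: step 3

Remark: the chlorobutenyl acetate building block is drawn as its E isomer; material that also holds the Z isomer can be used as such, because both isomers converge on the same equilibrating palladium allyl in the key step.

Step 1
Reactants: 1 phloroglucinol; 2 3-(3,4-dihydroxyphenyl)propanoic acid
Product: 3 3-(3,4-dihydroxyphenyl)-1-(2,4,6-trihydroxyphenyl)propan-1-one (3-hydroxyphloretin)
Conditions: BF3·OEt2 (solvent), 85 °C; then aq NaOAc
Reagents that add atoms: none
Why: BF3-mediated Friedel–Crafts acylation of the threefold-symmetric, most electron-rich ring by the free acid should give a single mono-ketone, because the first acyl group (held as a boron chelate) deactivates ring A towards a second acylation and the catechol ring is far less nucleophilic.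

Step 2
Reactants: 3 3-hydroxyphloretin; 4 (E)-4-chloro-3-methylbut-2-en-1-yl acetate
Product: 5 (E)-4-{4-[3-(3,4-dihydroxyphenyl)propanoyl]-3,5-dihydroxyphenoxy}-3-methylbut-2-en-1-yl acetate
Conditions: K2CO3 (1.0 equiv), 4 (1.05 equiv), DMF, 40 °C
Reagents that add atoms: none
Why: Williamson ether synthesis (SN2 at the primary allylic chloride): with one equivalent of carbonate only the 4'-hydroxyl para to the ketone should be ionised, since the 2'- and 6'-hydroxyls are chelated to the carbonyl and the catechol is markedly less acidic, and the acetate survives the anhydrous base.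

Step 3
Reactants: 5 (E)-4-{4-[3-(3,4-dihydroxyphenyl)propanoyl]-3,5-dihydroxyphenoxy}-3-methylbut-2-en-1-yl acetate
Product: 7 3-(3,4-dihydroxyphenyl)-1-(6,8-dihydroxy-3-methyl-2,5-dihydro-1-benzoxepin-7-yl)propan-1-one (target), via cyclohexadienone tautomer 6 (not isolated)
Conditions: Pd(PPh3)4 (5 mol %), THF (0.01 M), 45 °C, Ar; stopped at full conversion of 5
Reagents that add atoms: none
Why: Zerovalent palladium should ionise the allylic acetate to a cationic π-allylpalladium complex spanning C3–C4–C5, whose unsubstituted terminus C5 is attacked anti to the metal by the ring-A carbon between the ether oxygen and a free hydroxyl, giving cyclohexadienone 6, which tautomerises to phenol 7 while acetate takes up the proton. The closest known reaction type is the intramolecular Tsuji–Trost (Friedel–Crafts-type) C-allylation of phenols and acylphloroglucinols. The seven-membered ring closes in a 7-endo mode with respect to the allyl unit; the competing 5-exo attack at C3 would have to build a quaternary centre at the fully substituted terminus, against the usual preference of palladium allyls for attack at the less substituted end even when that gives the larger ring. No stereocentre is formed; the cis ring alkene is available because one of the two groups on C3 is necessarily anti, and π–σ–π interconversion should let the E-configured chain of 5 place its CH2O arm anti before the only productive closure (Curtin–Hammett). Site selectivity needs no control because ring A of 5 is twofold-symmetric, and O-allylation by the flanking hydroxyls cannot close a ring since it would require a meta-bridged ether. High dilution should suppress intermolecular allylation of the catechol, and stopping at full conversion should keep the allylic aryl ether of 7 from being ionised in turn.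

**Compound list**
1 | phloroglucinol (benzene-1,3,5-triol) | Oc1cc(O)cc(O)c1 | starting material
2 | 3-(3,4-dihydroxyphenyl)propanoic acid (dihydrocaffeic acid) | OC(=O)CCc1ccc(O)c(O)c1 | starting material
3 | 3-(3,4-dihydroxyphenyl)-1-(2,4,6-trihydroxyphenyl)propan-1-one (3-hydroxyphloretin) | O=C(CCc1ccc(O)c(O)c1)c1c(O)cc(O)cc1O | intermediate
4 | (E)-4-chloro-3-methylbut-2-en-1-yl acetate | C/C(CCl)=C\COC(C)=O | starting material
5 | (E)-4-{4-[3-(3,4-dihydroxyphenyl)propanoyl]-3,5-dihydroxyphenoxy}-3-methylbut-2-en-1-yl acetate | C/C(COc1cc(O)c(C(=O)CCc2ccc(O)c(O)c2)c(O)c1)=C\COC(C)=O | intermediate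
6 | cyclohexa-2,4-dienone tautomer of 7 (C5a sp3, C6 as ketone; racemic, stereocentre lost on tautomerisation) | CC1=CCC2C(OC1)=CC(O)=C(C(=O)CCc1ccc(O)c(O)c1)C2=O | intermediate (not isolated)
7 | 3-(3,4-dihydroxyphenyl)-1-(6,8-dihydroxy-3-methyl-2,5-dihydro-1-benzoxepin-7-yl)propan-1-one | CC1=CCc2c(cc(O)c(C(=O)CCc3ccc(O)c(O)c3)c2O)OC1 | target

Total step count: 3
Longest linear sequence: 3

**Steps most likely to fail**

1. Step 3. The ring may close at the substituted allyl terminus (5-exo) instead of at C5. Syn–anti equilibration of the π-allyl may be too slow, so that intermolecular O-allylation and oligomerisation take over. The cyclic allylic aryl ether of the product may be re-ionised, with a 1,3-shift of oxygen to a smaller ring. The fallback replaces the metal-allyl closure by a cationic one from a geometry-free precursor. It sets out from 3. Opening of 2-methyl-2-vinyloxirane (CC1(C=C)CO1) at its CH2 by the 4'-phenoxide (K2CO3 cat., DMF, 70 °C) should give the racemic tertiary allylic alcohol F1. Sc(OTf)3 (5 mol %) in MeNO2 at high dilution should ionise F1 to the allyl cation, either rotamer of which is accessible from the tertiary alcohol. Capture of its primary terminus by the ring-A carbon in a dehydrative Friedel–Crafts allylation (SN1') forms the same C5–C5a bond and returns to the route at 7.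

2. Step 2. Site selectivity may be lost through alkylation of a catechol oxygen, double alkylation, or C-alkylation of ring A. The fallback masks the catechol and sets out from 3. Dichlorodiphenylmethane (Ph2O, 175 °C) should convert only the catechol into the diphenylmethylene ketal F2. Alkylation with 4 under the conditions of step 2 should then give the 4'-O-alkyl ether F3, and cyclisation under the conditions of step 3 the cyclised ketal F4. Aqueous AcOH (80 %, reflux) should remove the ketal as benzophenone and return to the route at 7.

3. Step 1. O-acylation, diacylation or self-acylation of the acid to an indanone may compete, or conversion may stall because boron ties up the catechol. The fallback replaces the acylation by reductive ring opening of a flavanone. It sets out from none of the numbered compounds: commercial eriodictyol (O=C1CC(c2ccc(O)c(O)c2)Oc2cc(O)cc(O)c12, either enantiomer or the racemate) takes the place of 1 and 2. In aqueous KOH it should open to eriodictyol chalcone F5, which is hydrogenated in the same flask (H2, Pd/C, 25 °C) at the enone C=C only. Acidification returns to the route at 3.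

Further compounds
F1 | step 3 | rac-3-(3,4-dihydroxyphenyl)-1-[2,6-dihydroxy-4-(2-hydroxy-2-methylbut-3-enyloxy)phenyl]propan-1-one | CC(O)(C=C)COc1cc(O)c(C(=O)CCc2ccc(O)c(O)c2)c(O)c1
F2 | step 2 | 3-(2,2-diphenyl-1,3-benzodioxol-5-yl)-1-(2,4,6-trihydroxyphenyl)propan-1-one | O=C(CCc1ccc2OC(c3ccccc3)(c3ccccc3)Oc2c1)c1c(O)cc(O)cc1O
F3 | step 2 | (E)-4-{4-[3-(2,2-diphenyl-1,3-benzodioxol-5-yl)propanoyl]-3,5-dihydroxyphenoxy}-3-methylbut-2-en-1-yl acetate | C/C(COc1cc(O)c(C(=O)CCc2ccc3OC(c4ccccc4)(c4ccccc4)Oc3c2)c(O)c1)=C\COC(C)=O
F4 | step 2 | 1-(6,8-dihydroxy-3-methyl-2,5-dihydro-1-benzoxepin-7-yl)-3-(2,2-diphenyl-1,3-benzodioxol-5-yl)propan-1-one | CC1=CCc2c(cc(O)c(C(=O)CCc3ccc4OC(c5ccccc5)(c5ccccc5)Oc4c3)c2O)OC1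
F5 | step 1 | (E)-3-(3,4-dihydroxyphenyl)-1-(2,4,6-trihydroxyphenyl)prop-2-en-1-one (eriodictyol chalcone) | O=C(/C=C/c1ccc(O)c(O)c1)c1c(O)cc(O)cc1O
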